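**Plan**

1. Numbering: cyclohexane C1 (C–OH), C2, C3 (CHBr), C4 (CMeCl), C5, C6; cyclopentane C1' (quaternary, bonded to C1), C2' (CMe2), C3' (CHBr).
2. Cuts: the two halogens are removed first, back through an epoxide to a C3=C4 alkene. The resulting 1-hydroxy-4-methylcyclohex-3-ene is a ring-opened 2-methylbicyclo[3.1.0]hexan-2-ol, so a C1–C3 bond is added in thought and the C4–CH3 bond cut, which gives a bicyclo[3.1.0]hexan-2-one.
3. Feature used: in that bicycle C1, C2 and C3 form a cyclopropane fused to the five-membered ring C1–C3–C4–C5–C6. Cutting C3–C1 and C3–C2 leaves a carbene carbon C3 and a C1=C2 alkene joined by C4(=O)–C5–C6, a 1-diazohex-5-en-2-one. Further cuts at C4–C3, C1–C6 and C1–C2 lead to a C1' carboxylic acid.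
4. Forward order: chiral-pool cyclopentane, side chain, cyclopropane and cyclopentanone in one step, cyclohexene by cleavage of C1–C3, halogens last.
5. Stereochemistry: C1' comes from (−)-camphanic acid. C3' is set by reagent-controlled ketone reduction and SN2 inversion. C1 is set by the alkene face chosen by a chiral copper catalyst and is carried into the carbinol with inversion. C3 and C4 follow from hydroxyl-directed epoxidation, trans-diaxial opening and two bromonium-type shifts that keep each halogen on its own face.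

Key step: step 9

Assumption: in step 11 water is taken to enter C1 anti to the breaking C1–C3 bond, as in the opening of sabinene hydrate to terpinen-4-ol. Atom numbers in the Why lines are those of the target. Changes of the C1' descriptor along the route come from CIP priorities only, not from inversion.

**Route**

Step 1
Reactants: 1 (1S,4R)-4,7,7-trimethyl-3-oxo-2-oxabicyclo[2.2.1]heptane-1-carboxylic acid ((−)-camphanic acid)
Product: 4 (1R)-1,2,2-trimethyl-3-oxocyclopentane-1-carboxylic acid, via acyl azide 2 (not isolated), via isocyanate 3 (not isolated)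
Conditions: (PhO)2P(O)N3, Et3N, toluene, 80 °C; then 2 M aq NaOH, 60 °C; HCl to pH 2
Reagents that add atoms: aqueous sodium hydroxide, [Na+].[OH-] (water, O)
Why: Curtius rearrangement moves the bridgehead carbon C3' from carbon to nitrogen with retention, and the α-amino lactone formed on hydrolysis is an N,O-acetal that collapses to the C3' ketone and the C1' carboxylate (Curtius degradation of an α-acyloxy acid), leaving the quaternary C1' untouched.

Step 2
Reactants: 4 (1R)-1,2,2-trimethyl-3-oxocyclopentane-1-carboxylic acid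
Product: 6 (1R,3R)-3-hydroxy-1,2,2-trimethylcyclopentane-1-carboxylic acid, via acyloxyborane 5 (not isolated)
Conditions: (S)-Me-CBS oxazaborolidine (0.2 equiv), catecholborane (3 equiv), toluene, −78 → −40 °C; MeOH, then 1 M HCl
Reagents that add atoms: none
Why: Corey–Bakshi–Shibata reduction in which quaternary C2' is the large and C4'H2 the small flank of the ketone, so the (S)-catalyst should give the (3R)-alcohol with OH trans to the carboxyl group; the acid is masked in the flask as its acyloxyborane and returns on work-up, and any cis-hydroxy acid lactonises and is removed by base extraction.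

Step 3
Reactants: 6 (1R,3R)-3-hydroxy-1,2,2-trimethylcyclopentane-1-carboxylic acid
Product: 7 1-[(1R,3R)-3-hydroxy-1,2,2-trimethylcyclopentyl]ethan-1-one
Conditions: MeLi (4.5 equiv), Et2O, 0 → 35 °C; inverse quench into cold 1 M HCl
Reagents that add atoms: methyllithium, [Li]C
Why: Addition of methyllithium to the lithium carboxylate gives a dilithio gem-diolate that releases the methyl ketone only on hydrolysis (ketone synthesis from a carboxylic acid and an organolithium), the alkoxide at C3' being a spectator; this forms the C1–C2 bond.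

Step 4
Reactants: 7 1-[(1R,3R)-3-hydroxy-1,2,2-trimethylcyclopentyl]ethan-1-one
Product: 8 1-[(1R,3R)-3-hydroxy-1,2,2-trimethylcyclopentyl]ethenyl trifluoromethanesulfonate
Conditions: KN(SiMe3)2 (2.2 equiv), THF, −78 °C; PhNTf2 (1.05 equiv), −78 °C; aq NH4Cl
Reagents that add atoms: N-phenylbis(trifluoromethanesulfonimide), O=S(=O)(N(c1ccccc1)S(=O)(=O)C(F)(F)F)C(F)(F)F
Why: Only the acetyl methyl group carries enolisable hydrogens, so a single enolate forms and is O-sulfonylated at −78 °C much faster than the hindered secondary alkoxide (enol triflate formation).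

Step 5
Reactants: 8 1-[(1R,3R)-3-hydroxy-1,2,2-trimethylcyclopentyl]ethenyl trifluoromethanesulfonate
Product: 9 1-[(1R,3S)-3-bromo-1,2,2-trimethylcyclopentyl]ethenyl trifluoromethanesulfonate
Conditions: CBr4, PPh3, CH2Cl2, 0 → 40 °C
Reagents that add atoms: carbon tetrabromide, BrC(Br)(Br)Br
Why: Appel reaction in which bromide displaces the alkoxyphosphonium group by SN2 with inversion, turning (3R)-OH into (3S)-Br cis to the side chain; it is placed here because the enol triflate, unlike a carbonyl group anti to the leaving group, cannot take part as a neighbouring group, and displacements of this kind are precedented on 2,2-dimethylcyclopentanols with a quaternary C3.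

Step 6
Reactants: 9 1-[(1R,3S)-3-bromo-1,2,2-trimethylcyclopentyl]ethenyl trifluoromethanesulfonate; 10 ethyl 3-iodopropanoate
Product: 12 ethyl 4-[(1S,3S)-3-bromo-1,2,2-trimethylcyclopentyl]pent-4-enoate, via alkylzinc iodide 11 (not isolated)
Conditions: Zn dust (BrCH2CH2Br, Me3SiCl activation), 10, THF, 35 °C; then 9, Pd(PPh3)4 (5 mol %), THF, 50 °C
Reagents that add atoms: ethyl 3-iodopropanoate 10, CCOC(=O)CCI, transferred as its zinc reagent 11, CCOC(=O)CC[Zn]I
Why: Negishi coupling in which zerovalent palladium inserts into the vinyl C–OTf bond far faster than into the hindered secondary C–Br bond and the ester-bearing alkylzinc iodide transfers its primary alkyl group, forming the C1–C6 bond of the 1,1-disubstituted alkene.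

Step 7
Reactants: 12 ethyl 4-[(1S,3S)-3-bromo-1,2,2-trimethylcyclopentyl]pent-4-enoate
Product: 13 4-[(1S,3S)-3-bromo-1,2,2-trimethylcyclopentyl]pent-4-enoic acid
Conditions: LiOH·H2O, THF/MeOH/H2O, 23 °C; 1 M HCl
Reagents that add atoms: lithium hydroxide, [Li+].[OH-]
Why: Saponification of an unhindered primary-chain ester; the neopentyl-type secondary bromide is inert to aqueous hydroxide at room temperature.

Step 8
Reactants: 13 4-[(1S,3S)-3-bromo-1,2,2-trimethylcyclopentyl]pent-4-enoic acid; 14 (trimethylsilyl)diazomethane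
Product: 16 5-[(1S,3S)-3-bromo-1,2,2-trimethylcyclopentyl]-1-diazohex-5-en-2-one, via mixed anhydride 15 (not isolated)
Conditions: i-BuOCOCl, Et3N, THF, −20 °C; then Me3SiCHN2 (2 M in hexanes), MeCN, 0 → 23 °C
Reagents that add atoms: (trimethylsilyl)diazomethane 14, C[Si](C)(C)C=[N+]=[N-]
Why: C-acylation of the diazoalkane by a mixed carbonic anhydride with loss of the silyl group (diazoketone synthesis of the Arndt–Eistert type), chosen over the acid chloride so that no HCl meets the 1,1-disubstituted alkene; this forms the C4–C3 bond.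

Step 9
Reactants: 16 5-[(1S,3S)-3-bromo-1,2,2-trimethylcyclopentyl]-1-diazohex-5-en-2-one
Product: 17 (1R,5R)-5-[(1S,3S)-3-bromo-1,2,2-trimethylcyclopentyl]bicyclo[3.1.0]hexan-2-one
Conditions: CuOTf·½C6H6 (5 mol %), t-Bu-box [2,2′-(propane-2,2-diyl)bis(4-tert-butyl-4,5-dihydrooxazole)] (6 mol %, the enantiomer that furnishes 17), CH2Cl2, 23 °C, slow addition of 16
Reagents that add atoms: none
Why: Loss of N2 from 16 at monovalent copper gives an electrophilic copper carbenoid whose carbon (future C3) attacks the terminal alkene carbon C2 and then closes onto C1, the positive charge in the transition state being carried by the fully substituted C1. The closest known reaction type is the copper- or rhodium-catalysed intramolecular cyclopropanation of 1-diazohex-5-en-2-ones to bicyclo[3.1.0]hexan-2-ones. The cyclopropane closes by [2+1] addition of the carbenoid across C1=C2, and the cyclopentanone (C3, C4, C5, C6, C1) closes at the same time because the two-carbon tether delivers the carbenoid to the internal alkene carbon, which allows only the cis ring fusion. C1 and C3 form together, so their relative configuration is fixed by the fusion; which alkene face is taken, and with it the configuration of 17 relative to C1', is decided by the C2-symmetric bis(oxazoline) on copper, because C1' sits on a freely rotating bond and biases the faces only weakly. The selectivity needed is therefore face selectivity, secured by the ligand; chemoselectivity is secured by the substrate, since the atom five positions from the carbenoid is the alkene carbon itself and the adjacent C1' has no hydrogen, so 1,5 C–H insertion cannot compete, and slow addition suppresses carbene dimers.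

Step 10
Reactants: 17 (1R,5R)-5-[(1S,3S)-3-bromo-1,2,2-trimethylcyclopentyl]bicyclo[3.1.0]hexan-2-one
Product: 18 (1R,2S,5R)-5-[(1S,3S)-3-bromo-1,2,2-trimethylcyclopentyl]-2-methylbicyclo[3.1.0]hexan-2-ol
Conditions: MeMgBr, CeCl3, THF, −78 °C; aq NH4Cl
Reagents that add atoms: methylmagnesium bromide, C[Mg]Br
Why: Organocerium addition to the C4 ketone avoids enolisation and should bring the methyl group in anti to the cyclopropane methylene; the new carbinol configuration is of no consequence because C4 becomes trigonal in the next step.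

Step 11
Reactants: 18 (1R,2S,5R)-5-[(1S,3S)-3-bromo-1,2,2-trimethylcyclopentyl]-2-methylbicyclo[3.1.0]hexan-2-ol
Product: 19 (1R)-1-[(1R,3S)-3-bromo-1,2,2-trimethylcyclopentyl]-4-methylcyclohex-3-en-1-ol
Conditions: HClO4 (0.02 M), acetone/H2O 4:1, 0 °C; NaHCO3
Reagents that add atoms: water, O
Why: Ionisation of the tertiary cyclopropyl carbinol at C4 is assisted by the C1–C3 bond and water attacks C1 anti to that bond (cyclopropylcarbinyl-to-homoallyl rearrangement, as in the opening of sabinene hydrate to terpinen-4-ol), so the cyclopropane configuration becomes the (1R) carbinol configuration and the C3=C4 alkene appears; the acid is kept very dilute so that the product alcohol at C1 does not ionise.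

Step 12
Reactants: 19 (1R)-1-[(1R,3S)-3-bromo-1,2,2-trimethylcyclopentyl]-4-methylcyclohex-3-en-1-ol
Product: 20 (1R,3R,6S)-3-[(1R,3S)-3-bromo-1,2,2-trimethylcyclopentyl]-6-methyl-7-oxabicyclo[4.1.0]heptan-3-ol
Conditions: VO(acac)2 (5 mol %), t-BuOOH, toluene, 23 °C
Reagents that add atoms: tert-butyl hydroperoxide, CC(C)(C)OO
Why: Hydroxyl-directed epoxidation in which the vanadium-bound peroxide is delivered to the alkene face syn to the axial C1 hydroxyl, as known for terpinen-4-ol, fixing the epoxide oxygen on the hydroxyl face of C3 and C4.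

Step 13
Reactants: 20 (1R,3R,6S)-3-[(1R,3S)-3-bromo-1,2,2-trimethylcyclopentyl]-6-methyl-7-oxabicyclo[4.1.0]heptan-3-ol
Product: 21 (1R,3R,4R)-4-bromo-1-[(1R,3S)-3-bromo-1,2,2-trimethylcyclopentyl]-4-methylcyclohexane-1,3-diol
Conditions: LiBr, AcOH, THF, 0 → 23 °C
Reagents that add atoms: lithium bromide, [Li+].[Br-]
Why: Acid-assisted anti opening of the epoxide by bromide, in which the trans-diaxial path and attack at the tertiary carbon coincide at C4 (the cyclopentyl group anchors the chair), placing bromine axial on C4 on the face opposite to the hydroxyl groups and leaving an axial C3–OH.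

Step 14
Reactants: 21 (1R,3R,4R)-4-bromo-1-[(1R,3S)-3-bromo-1,2,2-trimethylcyclopentyl]-4-methylcyclohexane-1,3-diol
Product: 22 (1R,3R,4R)-4-bromo-1-[(1R,3S)-3-bromo-1,2,2-trimethylcyclopentyl]-3-chloro-4-methylcyclohexan-1-ol
Conditions: PPh3, CCl4, MeCN, 0 → 23 °C
Reagents that add atoms: carbon tetrachloride, ClC(Cl)(Cl)Cl
Why: Appel chlorination of the secondary alcohol with neighbouring-group participation, in which the anti-periplanar C4 bromine expels the phosphonium oxide to give a bromonium ion on the face opposite to the C1 hydroxyl and chloride opens it axially at C3 with net retention (as in the conversion of trans-2-bromocyclohexanol into trans-1-bromo-2-chlorocyclohexane); the tertiary C1–OH is not activated, and any chloride entering at C4 gives 23 directly.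

Step 15
Reactants: 22 (1R,3R,4R)-4-bromo-1-[(1R,3S)-3-bromo-1,2,2-trimethylcyclopentyl]-3-chloro-4-methylcyclohexan-1-ol
Product: 23 (1R,3S,4S)-3-bromo-1-[(1R,3S)-3-bromo-1,2,2-trimethylcyclopentyl]-4-chloro-4-methylcyclohexan-1-ol
Conditions: toluene, 90 °C, dark
Reagents that add atoms: none
Why: Thermal 1,2-interchange of trans-diaxial vicinal halogens (diaxial-to-diequatorial rearrangement, known for steroidal 5,6-dihalides and halogenated methylcyclohexane terpenoids), in which each halogen stays on its own face while bromine moves from C4 to C3 and chlorine from C3 to C4; relief of the syn-axial Cl/OH contact in 22 should favour 23.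

**Compound list**

1 | (1S,4R)-4,7,7-trimethyl-3-oxo-2-oxabicyclo[2.2.1]heptane-1-carboxylic acid ((−)-camphanic acid) | CC1(C)[C@]2(C(=O)O)CC[C@@]1(C)C(=O)O2 | starting material
2 | (1S,4R)-4,7,7-trimethyl-3-oxo-2-oxabicyclo[2.2.1]heptane-1-carbonyl azide | CC1(C)[C@]2(C(=O)N=[N+]=[N-])CC[C@@]1(C)C(=O)O2 | intermediate
3 | (1S,4R)-1-isocyanato-4,7,7-trimethyl-2-oxabicyclo[2.2.1]heptan-3-one | CC1(C)[C@]2(N=C=O)CC[C@@]1(C)C(=O)O2 | intermediate
4 | (1R)-1,2,2-trimethyl-3-oxocyclopentane-1-carboxylic acid | CC1(C)C(=O)CC[C@@]1(C)C(=O)O | intermediate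
5 | 1,3,2-benzodioxaborol-2-yl (1R)-1,2,2-trimethyl-3-oxocyclopentane-1-carboxylate | CC1(C)C(=O)CC[C@@]1(C)C(=O)OB1Oc2ccccc2O1 | intermediate
6 | (1R,3R)-3-hydroxy-1,2,2-trimethylcyclopentane-1-carboxylic acid | CC1(C)[C@H](O)CC[C@@]1(C)C(=O)O | intermediate
7 | 1-[(1R,3R)-3-hydroxy-1,2,2-trimethylcyclopentyl]ethan-1-one | CC1(C)[C@H](O)CC[C@@]1(C)C(C)=O | intermediate
8 | 1-[(1R,3R)-3-hydroxy-1,2,2-trimethylcyclopentyl]ethenyl trifluoromethanesulfonate | CC1(C)[C@H](O)CC[C@@]1(C)C(=C)OS(=O)(=O)C(F)(F)F | intermediate
9 | 1-[(1R,3S)-3-bromo-1,2,2-trimethylcyclopentyl]ethenyl trifluoromethanesulfonate | CC1(C)[C@@H](Br)CC[C@@]1(C)C(=C)OS(=O)(=O)C(F)(F)F | intermediate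
10 | ethyl 3-iodopropanoate | CCOC(=O)CCI | starting material
11 | (3-ethoxy-3-oxopropyl)zinc iodide | CCOC(=O)CC[Zn]I | intermediate
12 | ethyl 4-[(1S,3S)-3-bromo-1,2,2-trimethylcyclopentyl]pent-4-enoate | CC1(C)[C@@H](Br)CC[C@@]1(C)C(=C)CCC(=O)OCC | intermediate
13 | 4-[(1S,3S)-3-bromo-1,2,2-trimethylcyclopentyl]pent-4-enoic acid | CC1(C)[C@@H](Br)CC[C@@]1(C)C(=C)CCC(=O)O | intermediate
14 | (trimethylsilyl)diazomethane | C[Si](C)(C)C=[N+]=[N-] | starting material
15 | 4-[(1S,3S)-3-bromo-1,2,2-trimethylcyclopentyl]pent-4-enoic 2-methylpropyl carbonic anhydride | CC1(C)[C@@H](Br)CC[C@@]1(C)C(=C)CCC(=O)OC(=O)OCC(C)C | intermediate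
16 | 5-[(1S,3S)-3-bromo-1,2,2-trimethylcyclopentyl]-1-diazohex-5-en-2-one | CC1(C)[C@@H](Br)CC[C@@]1(C)C(=C)CCC(=O)C=[N+]=[N-] | intermediate
17 | (1R,5R)-5-[(1S,3S)-3-bromo-1,2,2-trimethylcyclopentyl]bicyclo[3.1.0]hexan-2-one | CC1(C)[C@@H](Br)CC[C@@]1(C)[C@]12C[C@H]1C(=O)CC2 | intermediate
18 | (1R,2S,5R)-5-[(1S,3S)-3-bromo-1,2,2-trimethylcyclopentyl]-2-methylbicyclo[3.1.0]hexan-2-ol | CC1(C)[C@@H](Br)CC[C@@]1(C)[C@]12C[C@H]1[C@@](C)(O)CC2 | intermediate
19 | (1R)-1-[(1R,3S)-3-bromo-1,2,2-trimethylcyclopentyl]-4-methylcyclohex-3-en-1-ol | CC1(C)[C@@H](Br)CC[C@@]1(C)[C@@]1(O)CCC(C)=CC1 | intermediate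
20 | (1R,3R,6S)-3-[(1R,3S)-3-bromo-1,2,2-trimethylcyclopentyl]-6-methyl-7-oxabicyclo[4.1.0]heptan-3-ol | CC1(C)[C@@H](Br)CC[C@@]1(C)[C@@]1(O)CC[C@]2(C)O[C@@H]2C1 | intermediate
21 | (1R,3R,4R)-4-bromo-1-[(1R,3S)-3-bromo-1,2,2-trimethylcyclopentyl]-4-methylcyclohexane-1,3-diol | CC1(C)[C@@H](Br)CC[C@@]1(C)[C@@]1(O)CC[C@@](C)(Br)[C@H](O)C1 | intermediate
22 | (1R,3R,4R)-4-bromo-1-[(1R,3S)-3-bromo-1,2,2-trimethylcyclopentyl]-3-chloro-4-methylcyclohexan-1-ol | CC1(C)[C@@H](Br)CC[C@@]1(C)[C@@]1(O)CC[C@@](C)(Br)[C@H](Cl)C1 | intermediate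
23 | (1R,3S,4S)-3-bromo-1-[(1R,3S)-3-bromo-1,2,2-trimethylcyclopentyl]-4-chloro-4-methylcyclohexan-1-ol | CC1(C)[C@@H](Br)CC[C@@]1(C)[C@@]1(O)CC[C@](C)(Cl)[C@@H](Br)C1 | target

Total step count: 15
Longest linear sequence: 15 steps (1 to 23)

**Steps most likely to fail**

Step 9. The alkene face may be chosen poorly, because C1' sits on a freely rotating bond and the ligand alone must decide, and the acceptor-only carbenoid may dimerise. The ligand enantiomer that delivers 17 is fixed in a first screen. The fallback changes the carbenoid to an acceptor/acceptor one, a class for which copper bis(oxazoline) catalysts are known to control the face on 1,1-disubstituted alkenes. It sets out from 12. Lithiated methyl 2,4,6-trimethylphenyl sulfone (2 equiv, THF, −78 °C) would give the β-keto sulfone F1. Diazo transfer (4-acetamidobenzenesulfonyl azide, Et3N, MeCN) would give the α-diazo-β-keto sulfone F2. CuOTf with the same ligand class in toluene would give the sulfonyl bicyclic ketone F3. Reductive removal of the sulfonyl group (SmI2, THF/MeOH, −78 °C) comes back to the route at 17.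

Step 5. Elimination towards C4' or a 1,2-methyl shift from C2' may outrun substitution at the neopentyl-type carbon. The fallback moves the substitution behind the cross-coupling and runs it as a sulfonate displacement. It sets out from 8. Negishi coupling with 11 under the conditions of step 6, with the free hydroxyl carried as its zinc alkoxide, would give the hydroxy ester F4. ClCH2SO2Cl and pyridine (CH2Cl2, 0 °C) would give the chloromethanesulfonate F5. Bu4NBr in toluene at 80 °C should then displace it with inversion and come back to the route at 12.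

Step 15. The tertiary bromide of 22 may lose HBr on heating, the equilibrium may not lie far enough on the side of 23, or the C1 hydroxyl may capture the ion pair. The fallback places the bromine on the face opposite to the hydroxyl by ether formation instead. It sets out from 19. NBS (CH2Cl2, 0 °C) would give the bridged bromo ether F6, with the C1 oxygen bonded to C4 and bromine on C3 anti to it. TiCl4 (CH2Cl2, −78 °C) is then meant to break the C4–O bond with help from the anti bromine and to hand chloride to C4 from the oxygen side, which comes back to the route at 23.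

**Further compounds**

F1 | step 9 | 5-[(1S,3S)-3-bromo-1,2,2-trimethylcyclopentyl]-1-(2,4,6-trimethylbenzenesulfonyl)hex-5-en-2-one | CC1(C)[C@@H](Br)CC[C@@]1(C)C(=C)CCC(=O)CS(=O)(=O)c1c(C)cc(C)cc1C
F2 | step 9 | 5-[(1S,3S)-3-bromo-1,2,2-trimethylcyclopentyl]-1-diazo-1-(2,4,6-trimethylbenzenesulfonyl)hex-5-en-2-one | CC1(C)[C@@H](Br)CC[C@@]1(C)C(=C)CCC(=O)C(=[N+]=[N-])S(=O)(=O)c1c(C)cc(C)cc1C
F3 | step 9 | (1S,5S)-5-[(1S,3S)-3-bromo-1,2,2-trimethylcyclopentyl]-1-(2,4,6-trimethylbenzenesulfonyl)bicyclo[3.1.0]hexan-2-one | CC1(C)[C@@H](Br)CC[C@@]1(C)[C@]12C[C@@]1(S(=O)(=O)c1c(C)cc(C)cc1C)C(=O)CC2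
F4 | step 5 | ethyl 4-[(1S,3R)-3-hydroxy-1,2,2-trimethylcyclopentyl]pent-4-enoate | CC1(C)[C@H](O)CC[C@@]1(C)C(=C)CCC(=O)OCC
F5 | step 5 | ethyl 4-[(1S,3R)-3-(chloromethanesulfonyloxy)-1,2,2-trimethylcyclopentyl]pent-4-enoate | CC1(C)[C@H](OS(=O)(=O)CCl)CC[C@@]1(C)C(=C)CCC(=O)OCC
F6 | step 15 | (1S,2S,4R)-2-bromo-4-[(1R,3S)-3-bromo-1,2,2-trimethylcyclopentyl]-1-methyl-7-oxabicyclo[2.2.1]heptane | CC1(C)[C@@H](Br)CC[C@@]1(C)[C@@]1(O2)CC[C@@]2(C)[C@@H](Br)C1
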